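**An impossible balance.** The birch run cannot have spent its electrophile one-for-one on nucleophile: by 40.0 min its readings show a loss of 54.4 mM, more than the 48 mM of nucleophile charged.

| flask | electrophile | nucleophile | free base | remark | time |
|---|---|---|---|---|---|
| birch | 72 mM | 48 mM | 57.6 mM | run made earlier |  |
| Monday's | 48 mM | 48.0 mM | 58.0 mM |  | 1.0 h |
| Sunday's | 48 mM | 48.0 mM | 86.0 mM |  | 1.0 h |
| Wednesday's | 48 mM | 48.0 mM | 130 mM |  | 1.0 h |

birch run (percent of the electrophile charged)

| time / min | electrophile / % | target / % |
|---|---|---|
| 3.00 | 78.7 | 12.2 |
| 6.00 | 61.6 | 17.8 |
| 15.0 | 42.2 | 22.1 |
| 40.0 | 24.5 | 20.8 |

(readings scatter by 1 percentage point)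

- no earlier run changes the charge of free base; that part of a forecast is a guess

- part of the electrophile that has reacted at the end, Monday's
- part of the electrophile that has reacted at the end, Sunday's
- part of the electrophile that has reacted at the end, Wednesday's
- what raising the concentration of free base from its lowest to its highest value here does to the part of the electrophile that has reacted (changes below 5 percentage points count as none) (it rises / it falls / no change)

**The ledger.** Keep the books on the electrophile, the peak the question concerns. The birch run was charged with 72 mM. At its last reading 17.6 mM still shows as electrophile and 15.0 mM as target. The other 39.4 mM has no peak among these readings, and that entry is larger than the target entry. So the books need an unseen entry, and you should reckon what has reacted from the electrophile peak, not from the target.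

**Counting turnovers.** At the last birch reading the turnover count stands at 3.08. The count is the charged [electrophile] over the remaining [electrophile], less one. If the loss is second order in [electrophile], which is my assumption, the count is the time measured in first half-lives, so it grows with charged [electrophile] times time. Monday's flask pairs 48 mM with 1.0 h, and that product equals the birch product. My count for Monday's flask is therefore 3.08, and the reacted share, count over count plus one, is 75.5%. The count has no free base in it and no earlier run varies that charge, so I guess the same share for Sunday's and Wednesday's flasks, hence no change.

**The forecast.** The forecast gives 94%, 97% and 98%, trend no change, holding that “double alkylation can consume all the electrophile”. Its Monday figure stands above mine; on the trend we agree.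

**The flask's answer.** Monday's flask gives 78.3%, Sunday's 78.4% and Wednesday's 78.7%, so the trend is no change, a change of 0.39 percentage points. At 1.00 h Monday's flask holds 21.7% electrophile, 27.1% target, 14.9% over-reaction product and 36.3% self-condensation product, a percentage in which each such product already counts as two.

    electrophile + nucleophile → acid set free + target (k = 1.20 /M/min)
    nucleophile + acid set free ⇌ protonated nucleophile, settled at all times (K = 1.40 × 10⁵ /M)
    acid set free + free base ⇌ salt of the base (K = 7200 /M, k = 21.0 /M/min)
    nucleophile + acid set free ⇌ idle adduct, settled at all times (K = 52.0 /M)
    2 electrophile → self-condensation product (k = 0.350 /M/min)
    nucleophile + target → over-reaction product (k = 1.20 /M/min)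

Read back from Monday's result, the count is 3.61, against my 3.08. Read at 4.0 h, Monday's flask has a count of 12.3, which reckons to 92.5%, and the flask gives 92.9%.

The earlier runs and the new flask are calculated with made-up constants; the scatter is artificial.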